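**Assumption:** The SMILES describes a cis-fused hydroazulene (7-5) core, not a hydrindane. I used the SMILES as given. The 7-ring carries the exocyclic methylene and the CMe2 group. The cyclopentane carries the angular methyl and the bicyclic acylal side chain.

## Retrosynthetic overview
1. Aplyviolene comes from acetylation of a bicyclic lactol. That lactol forms spontaneously from an open dialdehyde–acid when a dimethyl acetal and a tert-butyl ester are unmasked.
2. The acetal/ester precursor comes from a photoredox Giese addition of the hindered tertiary C-8 radical (from a tertiary oxalate) to an α-alkylidene enal. The radical is attacked on the convex face of the cis-hydroazulene.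
3. The tertiary oxalate comes from MeLi addition to a cis-hydroazulenone. That ketone comes from deconjugative protonation of an aldol-condensation enone.
4. The 7-5 core comes from a formal [5+2] annulation of cyclopentenone with sulcatone: Fe–H HAT Giese, then 7-ring aldol condensation. The cyclopentane forms first, then the 7-ring, then the THF/lactone last.
5. This avoids coupling two elaborate preformed fragments. Both halves are built from commodity ketones and aldehydes.

## Forward route

**Step 1**
Reactants: 1 cyclopent-2-en-1-one; 2 sulcatone (6-methylhept-5-en-2-one)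
Product: 3 rac-3-(2-methyl-6-oxoheptan-2-yl)cyclopentan-1-one
Conditions: Fe(acac)3 (1 equiv), PhSiH3 (2.5 equiv), EtOH, 60 °C; enone in 3-fold excess
Reagents that add atoms: none
Why: Fe–H hydrogen-atom transfer to the trisubstituted alkene of 2 gives a tertiary radical, which adds to the β-carbon of 1 (Mukaiyama/Baran-type HAT Giese) and creates the gem-dimethyl quaternary carbon and the C-3a stereocentre (racemic). Proposed new method: the closest precedent is HAT olefin–enone coupling; a hindered tertiary radical adding to the β-carbon of cyclopentenone extends it.

**Step 2**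
Reactants: 3
Product: 4 rac-4,4,8-trimethyl-3,3a,4,5,6,7-hexahydroazulen-1(2H)-one
Conditions: NaOEt (0.3 equiv), EtOH, reflux, 0.02 M (slow addition)
Reagents that add atoms: none
Why: The C-8a enolate closes onto the methyl ketone (7-ring intramolecular aldol condensation). The gem-dimethyl carbon gives a Thorpe–Ingold effect, and dehydration gives the conjugated α-alkylidene cyclopentanone. Proposed new method: this is a one-carbon homologue of the Hajos–Parrish-type aldol; the 1,8-diketone to 7-ring closure is the less common mode.

**Step 3**
Reactants: 4
Product: 5 rac-cis-4,4-dimethyl-8-methylideneoctahydroazulen-1(2H)-one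
Conditions: t-BuOK (1.2 equiv), THF, −78 → 0 °C; then AcOH (3 equiv) in THF at −78 °C
Reagents that add atoms: none
Why: Deconjugative protonation. γ-Deprotonation of the methyl group gives the extended dienolate. Kinetic α-protonation at C-8a gives the β,γ-enone with the exocyclic methylene. The proton arrives anti to the CMe2 group, so the ring fusion is cis (H-3a and H-8a on the same face).

**Step 4**
Reactants: 5
Product: 6 (3a,8a)-cis-4,4-dimethyl-8-methylideneoctahydroazulen-1(2H)-one, single enantiomer matching the target ring fusion
Conditions: preparative chiral-phase HPLC (Chiralpak IA, n-hexane/i-PrOH 99:1), rt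
Reagents that add atoms: none
Why: Physical enantiomer resolution. No catalytic enantioselective version of the HAT Giese is available, and the relative configuration was already fixed in Step 3, so only two enantiomers exist.

**Step 5**
Reactants: 6
Product: 7 1,4,4-trimethyl-8-methylideneoctahydroazulen-1-ol (Me on the convex face, OH concave)
Conditions: MeLi (1.5 equiv), anhydrous CeCl3 (1.5 equiv), THF, −78 °C
Reagents that add atoms: methyllithium, C[Li]
Why: Organocerium 1,2-addition suppresses enolisation of the acidic allylic α-H; the alcohol epimer does not matter because C-1 is later planarised as a radical.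

**Step 6**
Reactants: 7
Product: 8 methyl oxalate ester of 7
Conditions: ClC(=O)CO2Me (3 equiv), pyridine, DMAP (cat.), CH2Cl2, 0 °C → rt
Reagents that add atoms: methyl chlorooxoacetate, COC(=O)C(=O)Cl
Why: DMAP-catalysed acylation of the tertiary alcohol; no new stereocentre.

**Step 7**
Reactants: 8
Product: 9 cesium oxalate salt
Conditions: CsOH·H2O (1.0 equiv), MeOH/THF 1:4, 0 °C
Reagents that add atoms: cesium hydroxide, [Cs+].[OH-]
Why: Selective saponification of the unhindered methyl ester gives the photoredox-active alkyl cesium oxalate (Overman-type radical precursor).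

**Step 8**
Reactants: 10 pent-4-enoic acid
Product: 11 tert-butyl pent-4-enoate
Conditions: Boc2O (1.5 equiv), t-BuOH (3 equiv), DMAP (0.3 equiv), CH2Cl2, rt
Reagents that add atoms: di-tert-butyl dicarbonate, CC(C)(C)OC(=O)OC(=O)OC(C)(C)C; tert-butanol, CC(C)(C)O
Why: DMAP-catalysed tert-butyl esterification via a mixed anhydride; no stereocentre.

**Step 9**
Reactants: 11
Product: 12 tert-butyl 4-oxobutanoate
Conditions: O3, CH2Cl2/MeOH, −78 °C; then Me2S, rt
Reagents that add atoms: ozone, [O-][O+]=O
Why: Ozonolysis of the terminal alkene gives the aldehyde. The ester is unaffected, and this is the only alkene present.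

**Step 10**
Reactants: 12; 13 2,2-dimethoxyacetaldehyde
Product: 14 (E)-tert-butyl 3-formyl-5,5-dimethoxypent-3-enoate (α-alkylidene enal)
Conditions: pyrrolidine (0.2 equiv), PhCO2H (0.2 equiv), MeCN, 40 °C; 12 added slowly to excess 13
Reagents that add atoms: none
Why: Enamine-mediated crossed aldol condensation with a non-enolisable aldehyde gives the thermodynamic E-enal. This enal is the six-carbon "dialdehyde-acid" synthon, with C4 masked as the dimethyl acetal.

**Step 11**
Reactants: 9; 14
Product: 15 adduct (quaternary C-1 with the side chain: CH(CH(OMe)2)–CH(CHO)–CH2CO2tBu)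
Conditions: [Ir{dF(CF3)ppy}2(dtbbpy)]PF6 (2 mol%), DMF (0.05 M), H2O (2 equiv), blue LEDs (455 nm), rt; 14 in 3-fold excess
Reagents that add atoms: none
Why: Photoredox oxidation of the oxalate releases 2 CO2 and the tertiary radical. It adds to the β-carbon of enal 14 on the convex face (syn to H-3a/H-8a, anti to the C-8 methylene), which sets C-1 with Me concave. The α-formyl radical is reduced and protonated. Proposed new method: this is Overman-type oxalate Giese chemistry applied to a hindered trisubstituted α-alkylidene enal. The side-chain stereocentre next to the quaternary carbon is set by acceptor approach, and the one α to the aldehyde is epimerisable.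

**Step 12**
Reactants: 15
Product: 16 deacetylaplyviolene (bicyclic lactol-lactone)
Conditions: TMSOTf (4 equiv), 2,6-lutidine (6 equiv), CH2Cl2, 0 °C, 1 h; then H2O, rt
Reagents that add atoms: water, O
Why: TMSOTf/lutidine cleaves the tert-butyl ester and converts the dimethyl acetal to the aldehyde via a pyridinium intermediate, without strong acid. The resulting dialdehyde-acid closes to the acyloxy-hemiacetal, then to the 2,7-dioxabicyclo[3.2.1]octane hemiacetal. The bridgeheads are fixed by the bicycle, and the two α-centres can equilibrate so that the bicycle with the substituent syn to the lactone bridge is selected. Proposed new method: mechanism is Fujioka-type mild acetal deprotection followed by spontaneous pseudo-acid/lactol cascade, as in the biogenetic dialdehyde-acid to lactol closure.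

**Step 13**
Reactants: 16
Product: 17 aplyviolene
Conditions: Ac2O (5 equiv), pyridine, DMAP (cat.), CH2Cl2, 0 °C
Reagents that add atoms: acetic anhydride, CC(=O)OC(C)=O
Why: Acylation of the anomeric hydroxyl; the ring–chain-equilibrating hemiacetal gives the anomeric acetate with the acetoxy group on the anomerically favoured face.

## Compound list
1 | cyclopent-2-en-1-one | O=C1C=CCC1 | starting material
2 | 6-methylhept-5-en-2-one (sulcatone) | CC(=O)CCC=C(C)C | starting material
3 | rac-3-(2-methyl-6-oxoheptan-2-yl)cyclopentan-1-one | O=C1CC(CC1)C(C)(C)CCCC(C)=O | intermediate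
4 | rac-4,4,8-trimethyl-3,3a,4,5,6,7-hexahydroazulen-1(2H)-one | O=C1CCC2C1=C(C)CCCC2(C)C | intermediate
5 | rac-cis-4,4-dimethyl-8-methylideneoctahydroazulen-1(2H)-one (one enantiomer drawn) | C=C1CCCC(C)(C)[C@@H]2CCC(=O)[C@H]12 | intermediate
6 | resolved ketone (target ring-fusion configuration) | C=C1CCCC(C)(C)[C@@H]2CCC(=O)[C@H]12 | intermediate
7 | 1,4,4-trimethyl-8-methylideneoctahydroazulen-1-ol | C=C1CCCC(C)(C)[C@@H]2CC[C@](C)(O)[C@H]12 | intermediate
8 | methyl oxalate of 7 | C=C1CCCC(C)(C)[C@@H]2CC[C@](C)(OC(=O)C(=O)OC)[C@H]12 | intermediate
9 | cesium oxalate of 7 | C=C1CCCC(C)(C)[C@@H]2CC[C@](C)(OC(=O)C(=O)[O-])[C@H]12.[Cs+] | intermediate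
10 | pent-4-enoic acid | C=CCCC(=O)O | starting material
11 | tert-butyl pent-4-enoate | C=CCCC(=O)OC(C)(C)C | intermediate
12 | tert-butyl 4-oxobutanoate | O=CCCC(=O)OC(C)(C)C | intermediate
13 | 2,2-dimethoxyacetaldehyde | COC(OC)C=O | starting material
14 | (E)-tert-butyl 3-formyl-5,5-dimethoxypent-3-enoate | O=C/C(CC(=O)OC(C)(C)C)=C/C(OC)OC | intermediate
15 | radical adduct (ester/aldehyde/acetal; C-1 quaternary, side-chain α-CH as drawn, CH(CHO) centre unspecified) | C=C1CCCC(C)(C)[C@@H]2CC[C@@](C)([C@H](C(OC)OC)C(C=O)CC(=O)OC(C)(C)C)[C@H]12 | intermediate
16 | deacetylaplyviolene | C=C1CCCC(C)(C)[C@@H]2CC[C@@](C)([C@@H]3[C@@H]4OC(=O)C[C@H]3[C@H](O)O4)[C@H]12 | intermediate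
17 | aplyviolene | C=C1CCCC(C)(C)[C@@H]2CC[C@@](C)([C@@H]3[C@@H]4OC(=O)C[C@H]3[C@H](OC(C)=O)O4)[C@H]12 | target

## Totals
- **Total steps:** 13.
- **Longest linear sequence:** 10 steps, from cyclopent-2-enone through Steps 1–7, 11, 12 and 13.

## Three steps most likely to fail
1. **Step 11 (radical coupling).** Risks are the hindered adjacent quaternary/tertiary bond formation and the diastereoselectivity at the side-chain carbon next to C-1. Fallback: couple the same oxalate-derived radical to a preformed γ-alkoxybutenolide acceptor (Overman-type convergent coupling), then build the dioxabicycle from that lactone.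
2. **Step 2 (7-ring aldol condensation).** 1,8-Diketone to cycloheptene closure is entropically poor. Fallback: change the ring-closing disconnection to ring-closing metathesis of a cis-1,2-disubstituted cyclopentanone carrying a vinyl ketone and a reverse-prenyl vinyl group, then hydrogenate the ring alkene and methylenate the ketone.
3. **Step 12 (deprotection/cyclisation cascade).** The lactol may not form cleanly or with the right diastereomer. Fallback: carry the side chain as a C-4 acetal, a C-2 CH2OTBS and an ester. Form the bis-lactone acylal by acylal formation from the aldehyde and anhydride, reduce the γ-lactone chemoselectively with DIBAL to the lactol, and then acetylate (Step 13).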